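The leftover is what you read first: from 5.00 min on, the west run holds about 60.1% free monomer, and from 4.00 min on, the south run holds about 74.9%, so the run with more transfer agent keeps more.

| flask | free monomer | transfer agent | initiator | remark | time |
|---|---|---|---|---|---|
| west | 20 mM | 4 mM | 1 mol% | run made earlier |  |
| south | 20 mM | 9 mM | 1 mol% | run made earlier |  |
| flask | 20 mM | 6.00 mM | 1 mol% |  | 15 min |

| run | time / min | monomer in chains / % | free monomer / % |
|---|---|---|---|
| west | 1.50 | 27.5 | 71.7 |
| west | 5.00 | 37.8 | 61.0 |
| west | 8.00 | 38.0 | 60.6 |
| west | 12.0 | 39.3 | 59.9 |
| west | 20.0 | 38.7 | 58.9 |
| south | 4.00 | 24.8 | 75.9 |
| south | 8.00 | 24.4 | 74.7 |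
| south | 10.0 | 24.7 | 74.9 |
| south | 15.0 | 24.4 | 74.7 |
| south | 20.0 | 23.5 | 74.2 |

(standard deviation of a reading: 1 percentage point)

1. average number of monomer units in a chain (chains begun, living or dead) at 15 min
2. part of the free monomer that has reacted at 15 min

- the average divides the monomer in chains by the number of chains begun, living and dead together
- the earlier runs do not show the number of chains; that part of a forecast is a guess

Take a plateau, divide the charge by the part not yet in chains, take the natural logarithm and invert it: that is the stopping number. If chains grow steadily and die at a pace that climbs with the agent, at fixed initiator, it rises in a straight line with the agent. Two runs draw such a line but cannot test it.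

My first way counts monomer in chains. In both runs it reads flat within the scatter from 5.00 min on, earlier than the 15 min asked, so I read the flask on its plateau. The plateaus of 38.5% and 24.4% give stopping numbers 2.06 and 3.58, a rise per mM of agent of 0.304 /mM. At 6.00 mM the number is 2.67, so the flask should hold 31.2% in chains.

My second way puts the free monomer leftovers through the same reckoning. It gives 2.56, so 32.3% reacted. The ways part by 1.1 percentage points, and the readings of both runs fall short of the charge, by 1.5 points and 0.76 points, though that is near the scatter. Since c asks for the free monomer reacted, I take it from the second way. For dp the second way cheats, counting monomer that seems never to have entered chains. If each initiator starts one chain, which is a guess, the first way gives dp 31.2.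

The forecast says dp 30 (12 to 50) and c 32% (29% to 35%), holding that “the plateau marks their exhaustion rather than a slow rate”. Its c matches mine, and its dp stands below mine.

The flask gives dp 31.4 and c 32.3%.

    living end + transfer agent → dead chain (kL = 2.38 /M/s)
    free monomer + initiator → living end + monomer in chains (k = 3.71 /M/s)
    free monomer → decomposition product (k = 9.11 × 10⁻⁶ /s)
    living end + free monomer → dead end (k = 0.397 /M/s)
    free monomer + living end → monomer in chains + living end, rate k5*[living end]*[free monomer] (k = 38.0 /M/s)

The flask holds 31.4% in chains, a stopping number of 2.65. With the charges as they stand at the start of that flask, a living end has a pseudo-first-order half-life of 0.809 min against the transfer agent, shorter than the 1.5 min by dead end and short against 15 min. The same line at 10 mM of agent gives 3.89, hence 22.7% in chains, and that neighbour flask holds 22.8%, with dp 22.8.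

The earlier runs and the new flask were generated by integration on assumed constants; noise was put on by code.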